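**Retrosynthetic overview**
1. Target 17 is unmasked from deca-O-benzyl dimer 16 by one global hydrogenolysis.
2. Key disconnection: the interflavan C4(upper)–C8(lower) bond of 16, made by a new boron-directed ipso coupling of 4β-alkoxyflavan 6 with C8-trifluoroborate 13; this step sets C4 (R).
3. 6 comes from (−)-epicatechin 1 (two O-benzylations, DDQ C4–H alkoxylation); 13 comes from (+)-catechin 7 (benzylation, C8 bromination, O3 acylation with 10, Miyaura borylation, KHF2).
4. No ring is built: rings A, B and C of both units and the C2/C3 stereocentres come intact from the two natural flavan-3-ols; the order is upper unit, lower unit, union, deprotection.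

Assumption: simple reagents (BnBr, NBS, B2pin2, KHF2 and the like) are given with SMILES on the reagent lines and carry no number; the numbered starting materials are 1, 7 and 10.

**Route**

Step 1
Reactants: 1 (−)-epicatechin
Product: 2 5,7,3',4'-tetra-O-benzyl-(−)-epicatechin (2R,3R; 3-OH free)
Conditions: BnBr (4.4 equiv), K2CO3 (5 equiv), DMF, 0 °C → rt, Ar, dark
Reagents that add atoms: benzyl bromide BrCc1ccccc1
Why: Williamson etherification in which K2CO3 deprotonates only the four phenols, so the secondary 3-OH stays free and, at or below rt under argon, C2 and C3 are untouched.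

Step 2
Reactants: 2 5,7,3',4'-tetra-O-benzyl-(−)-epicatechin
Product: 4 3,5,7,3',4'-penta-O-benzyl-(−)-epicatechin (2R,3R), via sodium 3-alkoxide 3 (not isolated)
Conditions: NaH, THF–DMF (4:1), 0 °C; then BnBr, Bu4NI (cat.), 0 °C → rt
Reagents that add atoms: benzyl bromide BrCc1ccccc1
Why: Williamson etherification of the sodium alkoxide, which does not break the C3–O bond (3R retained) and gives an O3 cap that cannot bind boron in step 9 yet falls off in step 10.

Step 3
Reactants: 4 3,5,7,3',4'-penta-O-benzyl-(−)-epicatechin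
Product: 6 (2R,3R,4S)-3,5,7-tris(benzyloxy)-2-[3,4-bis(benzyloxy)phenyl]-4-(2-ethoxyethoxy)chromane (4β-alkoxy electrophile), via chroman-4-ylium hydroquinonate ion pair 5 (not isolated)
Conditions: DDQ (2 equiv), EtOCH2CH2OH (5 equiv), CH2Cl2, rt, dark
Reagents that add atoms: 2-ethoxyethanol CCOCCO
Why: DDQ benzylic C–H oxidation (hydride abstraction) removes the C4–H conjugated to the trioxygenated ring A to give the chroman-4-ylium 2,3-dichloro-5,6-dicyano-4-hydroxyphenolate ion pair 5, whose cation the alcohol traps anti to the 2-aryl/3-benzyloxy face (4β) while the hydroquinone anion takes up the proton; this C4 centre is provisional and is erased in step 9.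

Step 4
Reactants: 7 (+)-catechin
Product: 8 5,7,3',4'-tetra-O-benzyl-(+)-catechin (2R,3S; 3-OH free)
Conditions: BnBr (4.4 equiv), K2CO3 (5 equiv), DMF, 0 °C → rt, Ar
Reagents that add atoms: benzyl bromide BrCc1ccccc1
Why: Williamson etherification selective for the four phenols as in step 1, with no change at C2 or C3.

Step 5
Reactants: 8 5,7,3',4'-tetra-O-benzyl-(+)-catechin
Product: 9 8-bromo-5,7,3',4'-tetra-O-benzyl-(+)-catechin (2R,3S)
Conditions: NBS (1.0 equiv), CH2Cl2, −78 °C → rt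
Reagents that add atoms: N-bromosuccinimide O=C1CCC(=O)N1Br
Why: Electrophilic aromatic bromination, for which C8 of the 5,7-bis(benzyloxy) ring A is the established most reactive position and ring B is much less activated.

Step 6
Reactants: 9 8-bromo-5,7,3',4'-tetra-O-benzyl-(+)-catechin; 10 4-(benzyloxy)benzoyl chloride
Product: 11 (2R,3S)-5,7-bis(benzyloxy)-2-[3,4-bis(benzyloxy)phenyl]-8-bromochroman-3-yl 4-(benzyloxy)benzoate
Conditions: Et3N, DMAP (cat.), CH2Cl2, 0 °C → rt
Reagents that add atoms: none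
Why: DMAP-catalysed O-acylation (nucleophilic acyl substitution) of the only free hydroxyl, which leaves the C3–O bond intact so that 3S is retained.

Step 7
Reactants: 11 8-bromo ester
Product: 12 (2R,3S)-5,7-bis(benzyloxy)-2-[3,4-bis(benzyloxy)phenyl]-8-(4,4,5,5-tetramethyl-1,3,2-dioxaborolan-2-yl)chroman-3-yl 4-(benzyloxy)benzoate
Conditions: Pd2(dba)3 (2.5 mol %), SPhos (10 mol %), B2pin2 (2 equiv), KOAc (3 equiv), 1,4-dioxane, 100 °C
Reagents that add atoms: bis(pinacolato)diboron CC1(C)OB(OC1(C)C)B1OC(C)(C)C(C)(C)O1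
Why: Miyaura borylation in which SPhos-ligated zerovalent palladium inserts into the hindered, electron-rich C8–Br bond and acetate-assisted transmetalation with B2pin2 tolerates the ester and the benzyl ethers.

Step 8
Reactants: 12 8-pinacolboronate ester
Product: 13 potassium trifluoro{(2R,3S)-5,7-bis(benzyloxy)-2-[3,4-bis(benzyloxy)phenyl]-3-[4-(benzyloxy)benzoyloxy]chroman-8-yl}borate
Conditions: KHF2 (aq., 5 equiv), THF–MeOH, 0 °C → rt; acetone extraction, precipitation with Et2O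
Reagents that add atoms: potassium hydrogen difluoride F.[F-].[K+]
Why: Boronate-to-trifluoroborate exchange with bifluoride gives a storable ate salt whose boron-bearing C8 is the activated nucleophilic carbon, with no stereocentre involved and the ester stable to the brief mildly acidic treatment.

Step 9
Reactants: 6 4β-(2-ethoxyethoxy) penta-O-benzyl-epicatechin (1.0 equiv); 13 C8-trifluoroborate of the catechin ester (1.2 equiv)
Product: 16 deca-O-benzyl dimer: 8-[(2R,3R,4R)-3,5,7-tris(benzyloxy)-2-[3,4-bis(benzyloxy)phenyl]chroman-4-yl]-(2R,3S)-5,7-bis(benzyloxy)-2-[3,4-bis(benzyloxy)phenyl]chroman-3-yl 4-(benzyloxy)benzoate, via C8 aryldifluoroborane 14 (not isolated), via chroman-4-ylium borate ion pair 15 (not isolated)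
Conditions: 13, BF3·OEt2 (1.1 equiv), 4 Å MS, CH2Cl2–MeCN (4:1), −40 °C, 15 min; then 6 added dropwise, −40 → −10 °C; then H2O
Reagents that add atoms: none
Why: Proposed new method: boron-directed ipso interflavan coupling (a deborylative Friedel–Crafts alkylation), in which BF3·OEt2 strips one fluoride from 13 to give the Lewis acidic aryldifluoroborane 14, which itself binds and removes the chelating 2-ethoxyethoxy group from C4 of 6, so that the C4 chroman-4-ylium ion exists only as contact ion pair 15 with the aryl(2-ethoxyethoxy)difluoroborate and takes the aryl group from boron through its boron-bearing ipso carbon C8 (SE2-type ipso substitution at the C–B bond) on the face anti to the cis 2-aryl and 3-benzyloxy groups (3,4-trans, 4β, new centre 4R), releasing F2B–OCH2CH2OEt, which the aqueous quench hydrolyses; because only C8 carries boron, no free BF3 remains and the cation is made only by the nucleophile that consumes it, the 4→6 isomer, self-condensation of 6 and a large excess of nucleophile should be avoided; the closest known reaction types are the BF3-promoted substitution of mixed acetals (oxocarbenium ions) by potassium aryltrifluoroborates and the Lewis-acid-catalysed C4–C8 Friedel–Crafts condensation of 4-alkoxyflavans with C8–H flavan nucleophiles.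

Step 10
Reactants: 16 deca-O-benzyl dimer
Product: 17 target
Conditions: H2 (1 atm), Pd(OH)2/C, THF–MeOH–H2O (20:20:1), rt; filtration, Sephadex LH-20, lyophilisation
Reagents that add atoms: none
Why: Catalytic hydrogenolysis cleaves the nine phenolic and one aliphatic O-benzyl groups under neutral conditions, to which the aryl ester, the interflavan C–C bond, the ring C ethers and all five stereocentres are inert.

**Compound list**
1 | (−)-epicatechin, (2R,3R)-2-(3,4-dihydroxyphenyl)chromane-3,5,7-triol | O[C@@H]1Cc2c(O)cc(O)cc2O[C@@H]1c1ccc(O)c(O)c1 | starting material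
2 | 5,7,3',4'-tetra-O-benzyl-(−)-epicatechin, (2R,3R)-5,7-bis(benzyloxy)-2-[3,4-bis(benzyloxy)phenyl]chroman-3-ol | O[C@@H]1Cc2c(OCc3ccccc3)cc(OCc3ccccc3)cc2O[C@@H]1c1ccc(OCc2ccccc2)c(OCc2ccccc2)c1 | intermediate
3 | sodium (2R,3R)-5,7-bis(benzyloxy)-2-[3,4-bis(benzyloxy)phenyl]chroman-3-olate (not isolated) | [Na+].[O-][C@@H]1Cc2c(OCc3ccccc3)cc(OCc3ccccc3)cc2O[C@@H]1c1ccc(OCc2ccccc2)c(OCc2ccccc2)c1 | intermediate
4 | 3,5,7,3',4'-penta-O-benzyl-(−)-epicatechin, (2R,3R)-3,5,7-tris(benzyloxy)-2-[3,4-bis(benzyloxy)phenyl]chromane | C(c1ccccc1)O[C@@H]1Cc2c(OCc3ccccc3)cc(OCc3ccccc3)cc2O[C@@H]1c1ccc(OCc2ccccc2)c(OCc2ccccc2)c1 | intermediate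
5 | (2R,3R)-3,5,7-tris(benzyloxy)-2-[3,4-bis(benzyloxy)phenyl]chroman-4-ylium 2,3-dichloro-5,6-dicyano-4-hydroxyphenolate, the ion pair formed by hydride transfer from C4 of 4 to DDQ (not isolated) | [CH+]1c2c(OCc3ccccc3)cc(OCc3ccccc3)cc2O[C@H](c2ccc(OCc3ccccc3)c(OCc3ccccc3)c2)[C@@H]1OCc1ccccc1.[O-]c1c(Cl)c(Cl)c(O)c(C#N)c1C#N | intermediate
6 | (2R,3R,4S)-3,5,7-tris(benzyloxy)-2-[3,4-bis(benzyloxy)phenyl]-4-(2-ethoxyethoxy)chromane (4-alkoxy trans to 3-OBn) | CCOCCO[C@H]1c2c(OCc3ccccc3)cc(OCc3ccccc3)cc2O[C@H](c2ccc(OCc3ccccc3)c(OCc3ccccc3)c2)[C@@H]1OCc1ccccc1 | intermediate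
7 | (+)-catechin, (2R,3S)-2-(3,4-dihydroxyphenyl)chromane-3,5,7-triol | O[C@H]1Cc2c(O)cc(O)cc2O[C@@H]1c1ccc(O)c(O)c1 | starting material
8 | 5,7,3',4'-tetra-O-benzyl-(+)-catechin, (2R,3S)-5,7-bis(benzyloxy)-2-[3,4-bis(benzyloxy)phenyl]chroman-3-ol | O[C@H]1Cc2c(OCc3ccccc3)cc(OCc3ccccc3)cc2O[C@@H]1c1ccc(OCc2ccccc2)c(OCc2ccccc2)c1 | intermediate
9 | 8-bromo-5,7,3',4'-tetra-O-benzyl-(+)-catechin, (2R,3S)-5,7-bis(benzyloxy)-2-[3,4-bis(benzyloxy)phenyl]-8-bromochroman-3-ol | O[C@H]1Cc2c(OCc3ccccc3)cc(OCc3ccccc3)c(Br)c2O[C@@H]1c1ccc(OCc2ccccc2)c(OCc2ccccc2)c1 | intermediate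
10 | 4-(benzyloxy)benzoyl chloride | O=C(Cl)c1ccc(OCc2ccccc2)cc1 | starting material
11 | (2R,3S)-5,7-bis(benzyloxy)-2-[3,4-bis(benzyloxy)phenyl]-8-bromochroman-3-yl 4-(benzyloxy)benzoate | O=C(O[C@H]1Cc2c(OCc3ccccc3)cc(OCc3ccccc3)c(Br)c2O[C@@H]1c1ccc(OCc2ccccc2)c(OCc2ccccc2)c1)c1ccc(OCc2ccccc2)cc1 | intermediate
12 | (2R,3S)-5,7-bis(benzyloxy)-2-[3,4-bis(benzyloxy)phenyl]-8-(4,4,5,5-tetramethyl-1,3,2-dioxaborolan-2-yl)chroman-3-yl 4-(benzyloxy)benzoate | O=C(O[C@H]1Cc2c(OCc3ccccc3)cc(OCc3ccccc3)c(B3OC(C)(C)C(C)(C)O3)c2O[C@@H]1c1ccc(OCc2ccccc2)c(OCc2ccccc2)c1)c1ccc(OCc2ccccc2)cc1 | intermediate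
13 | potassium trifluoro{(2R,3S)-5,7-bis(benzyloxy)-2-[3,4-bis(benzyloxy)phenyl]-3-[4-(benzyloxy)benzoyloxy]chroman-8-yl}borate | [K+].O=C(O[C@H]1Cc2c(OCc3ccccc3)cc(OCc3ccccc3)c([B-](F)(F)F)c2O[C@@H]1c1ccc(OCc2ccccc2)c(OCc2ccccc2)c1)c1ccc(OCc2ccccc2)cc1 | intermediate
14 | (2R,3S)-5,7-bis(benzyloxy)-2-[3,4-bis(benzyloxy)phenyl]-8-(difluoroboryl)chroman-3-yl 4-(benzyloxy)benzoate (not isolated) | O=C(O[C@H]1Cc2c(OCc3ccccc3)cc(OCc3ccccc3)c(B(F)F)c2O[C@@H]1c1ccc(OCc2ccccc2)c(OCc2ccccc2)c1)c1ccc(OCc2ccccc2)cc1 | intermediate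
15 | (2R,3R)-3,5,7-tris(benzyloxy)-2-[3,4-bis(benzyloxy)phenyl]chroman-4-ylium {(2R,3S)-5,7-bis(benzyloxy)-2-[3,4-bis(benzyloxy)phenyl]-3-[4-(benzyloxy)benzoyloxy]chroman-8-yl}(2-ethoxyethoxy)difluoroborate, the contact ion pair formed when 14 takes the 2-ethoxyethoxy group of 6 (not isolated) | [CH+]1c2c(OCc3ccccc3)cc(OCc3ccccc3)cc2O[C@H](c2ccc(OCc3ccccc3)c(OCc3ccccc3)c2)[C@@H]1OCc1ccccc1.O=C(O[C@H]1Cc2c(OCc3ccccc3)cc(OCc3ccccc3)c([B-](F)(F)OCCOCC)c2O[C@@H]1c1ccc(OCc2ccccc2)c(OCc2ccccc2)c1)c1ccc(OCc2ccccc2)cc1 | intermediate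
16 | deca-O-benzyl dimer: upper (2R,3R,4R)-3,5,7-tris(benzyloxy)-2-[3,4-bis(benzyloxy)phenyl]chroman-4-yl unit bonded through C4 (trans to its 3-OBn) to C8 of (2R,3S)-5,7-bis(benzyloxy)-2-[3,4-bis(benzyloxy)phenyl]chroman-3-yl 4-(benzyloxy)benzoate | O=C(O[C@H]1Cc2c(OCc3ccccc3)cc(OCc3ccccc3)c([C@H]3c4c(OCc5ccccc5)cc(OCc5ccccc5)cc4O[C@H](c4ccc(OCc5ccccc5)c(OCc5ccccc5)c4)[C@@H]3OCc3ccccc3)c2O[C@@H]1c1ccc(OCc2ccccc2)c(OCc2ccccc2)c1)c1ccc(OCc2ccccc2)cc1 | intermediate
17 | CNP0288594.1: (2R,3S)-2-(3,4-dihydroxyphenyl)-8-[(2R,3R,4R)-2-(3,4-dihydroxyphenyl)-3,5,7-trihydroxychroman-4-yl]-5,7-dihydroxychroman-3-yl 4-hydroxybenzoate | O=C(O[C@H]1Cc2c(O)cc(O)c([C@H]3c4c(O)cc(O)cc4O[C@H](c4ccc(O)c(O)c4)[C@@H]3O)c2O[C@@H]1c1ccc(O)c(O)c1)c1ccc(O)cc1 | target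

**Totals**
Total step count: 10. Longest linear sequence: 7 steps (steps 4 to 10, from (+)-catechin 7).

**Three steps most likely to fail**

Step 9 (the proposed new coupling). The electron-rich aryl boron species 13/14 may protodeboronate, fluoride abstraction from the poorly soluble salt may be slow, or the ion pair 15 may not transfer the aryl group cleanly. The fallback uses known chemistry. It sets out from 8 and comes back to the route at 16. Alcohol 8 is acylated with 10 (Et3N, DMAP, CH2Cl2) to give 5,7,3',4'-tetra-O-benzyl-(+)-catechin 3-O-[4-(benzyloxy)benzoate] F1, the plain C8–H nucleophile. F1 (3 equiv, excess recovered) is then condensed with 6 under TMSOTf (catalytic) in CH2Cl2 at −78 °C. This is the classical Lewis-acid-catalysed Friedel–Crafts C4→C8 flavan condensation; the same substrate control gives the 4β product 16, and a minor 4→6 isomer is removed by chromatography.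

Step 7 (Miyaura borylation of the di-ortho-alkoxy aryl bromide). Oxidative addition may be slow and hydrodebromination may compete. The fallback replaces palladium catalysis by halogen–metal exchange and moves the acylation after borylation. It sets out from 9 and comes back at 12. Bromo alcohol 9 is treated with n-BuLi (2.2 equiv, THF, −78 °C) to give the 8-lithio lithium 3-alkoxide of tetra-O-benzylcatechin F2. F2 is quenched with 2-isopropoxy-4,4,5,5-tetramethyl-1,3,2-dioxaborolane and aqueous NH4Cl to give 8-(4,4,5,5-tetramethyl-1,3,2-dioxaborolan-2-yl)-5,7,3',4'-tetra-O-benzyl-(+)-catechin F3. Acylation of F3 with 10 (Et3N, DMAP, CH2Cl2) returns 12.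

Step 1 (benzylation of unprotected epicatechin). Base can epimerise C2 of the free phenol and cause C-benzylation, so yields vary. The fallback builds the epicatechin unit from the catechin series by inverting C3. It sets out from 8 and comes back at 2. Alcohol 8 is oxidised with Dess–Martin periodinane (wet CH2Cl2, rt) to (2R)-5,7-bis(benzyloxy)-2-[3,4-bis(benzyloxy)phenyl]chroman-3-one F4, which is used at once. Reduction with LiBH(s-Bu)3 (THF, −78 °C) delivers hydride to the face opposite the C2 aryl group and gives the 2,3-cis alcohol 2.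

**Further compounds**
F1 | step 9 | (2R,3S)-5,7-bis(benzyloxy)-2-[3,4-bis(benzyloxy)phenyl]chroman-3-yl 4-(benzyloxy)benzoate | O=C(O[C@H]1Cc2c(OCc3ccccc3)cc(OCc3ccccc3)cc2O[C@@H]1c1ccc(OCc2ccccc2)c(OCc2ccccc2)c1)c1ccc(OCc2ccccc2)cc1
F2 | step 7 | lithium (2R,3S)-5,7-bis(benzyloxy)-2-[3,4-bis(benzyloxy)phenyl]-8-lithiochroman-3-olate | [Li]O[C@H]1Cc2c(OCc3ccccc3)cc(OCc3ccccc3)c([Li])c2O[C@@H]1c1ccc(OCc2ccccc2)c(OCc2ccccc2)c1
F3 | step 7 | (2R,3S)-5,7-bis(benzyloxy)-2-[3,4-bis(benzyloxy)phenyl]-8-(4,4,5,5-tetramethyl-1,3,2-dioxaborolan-2-yl)chroman-3-ol | O[C@H]1Cc2c(OCc3ccccc3)cc(OCc3ccccc3)c(B3OC(C)(C)C(C)(C)O3)c2O[C@@H]1c1ccc(OCc2ccccc2)c(OCc2ccccc2)c1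
F4 | step 1 | (2R)-5,7-bis(benzyloxy)-2-[3,4-bis(benzyloxy)phenyl]chroman-3-one | O=C1Cc2c(OCc3ccccc3)cc(OCc3ccccc3)cc2O[C@@H]1c1ccc(OCc2ccccc2)c(OCc2ccccc2)c1
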